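all flasks: electrophile 0.10 M

| run | nucleophile | protic impurity | remark | time |
|---|---|---|---|---|
| ash | 0.095 M | 0.010 M | run made earlier |  |
| alder | 0.095 M | 0.040 M | run made earlier |  |
| flask | 0.0950 M | 0.0200 M |  | 6.0 min |

| run | time / min | electrophile / % | product / % |
|---|---|---|---|
| ash | 0.417 | 68 | 21 |
| ash | 0.833 | 67 | 23 |
| ash | 2.00 | 63 | 27 |
| ash | 5.00 | 61 | 30 |
| alder | 0.417 | 48 | 19 |
| alder | 0.833 | 40 | 19 |
| alder | 2.00 | 37 | 17 |
| alder | 5.00 | 34 | 21 |

(readings scatter by 2 percentage points)

- the earlier runs do not show how much of nucleophile is bound; that part of a forecast is a guess

- part of the electrophile that has reacted at 6.0 min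
- share of the unused nucleophile that is free and not bound as protonated nucleophile, at 6.0 min

- Time came first: between 2.00 min and 5.00 min the electrophile fell by 2 percentage points in ash and 3 points in alder, close to the scatter of 2 points, so I let the last readings stand for 6.0 min in the new flask.
- At those last readings, electrophile plus product fell short of the charge by 9.00% in ash and 45.0% in alder. That is 0.00900 M against 0.010 M of protic impurity, and 0.0450 M against 0.040 M.
- So I took one electrophile lost per protic impurity, the limiting reagent of that loss, and for the new flask defined the quench share, [protic impurity] charged over [electrophile] charged: 20.0%.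
- For product I first worked on a logarithmic axis, where the new flask stands 0.500 of the way from ash to alder. Between 30% and 21% that gave 25.5%.
- That was the weak link: the shortfall grew 5.00-fold for a 4.00-fold charge, roughly with the charge and not its logarithm. Redrawn straight in the charge, product came to 27.0%, and I committed to 47.0% reacted. The free share could be a guess at best.
- The forecast gave 49% reacted, 2 points above my figure, and 8% free, on the ground that “The near-stalled rate implies far less, only a few percent.”
- The new flask gave 46.9% reacted and 2.25% free, so the forecast's reacted part was within tolerance and its free share 5.8 points too high. At 6.00 min, free nucleophile in the new flask was 0.534% of its charge, beside 0.0220 M of protonated nucleophile. Taking the quench share from the result left 26.9%; the flask held 26.9% product and 20.0% quenched substrate.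

    nucleophile + acid set free ⇌ protonated nucleophile, settled at all times (K = 8900 L mol⁻¹)
    electrophile + nucleophile → acid set free + product (k = 0.209 L mol⁻¹ s⁻¹)
    2 nucleophile → homo dimer (k = 0.386 L mol⁻¹ s⁻¹)
    electrophile + protic impurity → quenched substrate (k = 1.51 L mol⁻¹ s⁻¹)

- In a neighbour flask, charged with 0.40 M of electrophile and the same protic impurity, the quench share came to 5.00%. The computed neighbour flask reached 17.0% reacted at 6.00 min, with 5.00% quenched substrate and 12.0% product.

The earlier runs and the new flask are calculated for substances that don't exist; noise was put on by code.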